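**Retrosynthetic overview**
1. C20=C21 (Z-ylidene butenolide): aldehyde 24 plus C-5-lithiated 4-O-methyl-3-methyltetronate (aldol, then mesylate elimination); O-demethylation is the last step.
2. C13–C15: B-alkyl Suzuki coupling of Z-vinyl iodide 16 with hydroborated (S)-2-methylpent-4-en-1-ol 21; C-18 comes from an Evans allylation.
3. C12=C13: Z-selective α-iodoethylidene Wittig on aldehyde 11. C7=C8 (E) and C10–C11: Johnson–Claisen rearrangement of allylic alcohol 5 (furylethyl Grignard plus methacrolein).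
4. Rings: none is formed; the 3-substituted furan and the butenolide are bought intact (2-(furan-3-yl)ethanol, 3-methyltetronic acid).

Assumption: the SMILES is read as the (7E,12Z,18S,20Z) target (numbering: furan C1–C4, chain C5–C20, butenolide C21–C24); 2-(furan-3-yl)ethanol, (4R)-4-benzyl-3-propanoyl-1,3-oxazolidin-2-one and 3-methyltetronic acid are taken as purchasable.

**Route**

Step 1
Reactants: 1 2-(furan-3-yl)ethanol
Product: 2 3-(2-bromoethyl)furan
Conditions: CBr4, PPh3, CH2Cl2, 0 °C to rt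
Reagents that add atoms: carbon tetrabromide, BrC(Br)(Br)Br
Why: Appel reaction, in which the alkoxyphosphonium ion of the primary alcohol is displaced by bromide (SN2) under neutral conditions that leave the acid-sensitive furan untouched.

Step 2
Reactants: 2 3-(2-bromoethyl)furan; 3 methacrolein (2-methylprop-2-enal)
Product: 5 racemic 5-(furan-3-yl)-2-methylpent-1-en-3-ol, via Grignard reagent 4 (not isolated)
Conditions: Mg, THF, rt; then 3, −78 to 0 °C; aq. NH4Cl
Reagents that add atoms: none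
Why: Grignard formation followed by 1,2-addition to the enal carbonyl gives the secondary allylic alcohol, deliberately as a racemate because this stereocenter is erased in step 3.

Step 3
Reactants: 5 racemic 5-(furan-3-yl)-2-methylpent-1-en-3-ol; 6 triethyl orthoacetate
Product: 9 ethyl (4E)-7-(furan-3-yl)-4-methylhept-4-enoate, via mixed orthoester 7 (not isolated), via ketene acetal 8 (not isolated)
Conditions: 6 (6 equiv), EtCO2H (cat.), 140 °C, EtOH distilled off
Reagents that add atoms: none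
Why: Johnson–Claisen rearrangement, whose chair transition state places the furylethyl group equatorial so that the new trisubstituted alkene is formed E (typically at least 95:5) while the carbinol stereocenter is destroyed and a two-carbon ester arm is added.

Step 4
Reactants: 9 ethyl (4E)-7-(furan-3-yl)-4-methylhept-4-enoate
Product: 11 (4E)-7-(furan-3-yl)-4-methylhept-4-enal, via aluminium hemiacetal 10 (not isolated)
Conditions: i-Bu2AlH (1.05 equiv), CH2Cl2, −78 °C; aq. KNaC4H4O6 (potassium sodium tartrate)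
Reagents that add atoms: none
Why: Partial ester reduction, in which the tetrahedral aluminium hemiacetal is stable at −78 °C and collapses to the aldehyde only on aqueous work-up, so over-reduction is avoided and the alkene and furan are inert.

Step 5
Reactants: 11 (4E)-7-(furan-3-yl)-4-methylhept-4-enal; 12 ethyltriphenylphosphonium iodide
Product: 16 3-[(3E,7Z)-8-iodo-4-methylnona-3,7-dien-1-yl]furan, via ethylidenetriphenylphosphorane 13 (not isolated), via (1-iodoethyl)triphenylphosphonium iodide 14 (not isolated), via (1-iodoethylidene)triphenylphosphorane 15 (not isolated)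
Conditions: 12, n-BuLi, THF, 0 °C to rt; I2, −78 °C; NaN(SiMe3)2, −78 to −20 °C; then 11, −78 °C to rt
Reagents that add atoms: iodine, [I][I]
Why: Stork–Zhao-type Wittig olefination with the non-stabilised α-iodo ylide under kinetic control gives the Z-vinyl iodide (iodine cis to the chain, typically about 10:1, minor E isomer removed by chromatography), which fixes the later 12Z geometry.

Step 6
Reactants: 17 (4R)-4-benzyl-3-propanoyl-1,3-oxazolidin-2-one; 18 allyl iodide (3-iodoprop-1-ene)
Product: 20 (4R)-4-benzyl-3-[(2S)-2-methylpent-4-enoyl]-1,3-oxazolidin-2-one, via sodium Z-enolate 19 (not isolated)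
Conditions: NaN(SiMe3)2, THF, −78 °C; then 18, −78 to −40 °C
Reagents that add atoms: none
Why: Evans asymmetric alkylation, in which the chelated Z-enolate is shielded on one face by the (R)-benzyl group so that allyl iodide enters from the opposite face and sets the (S) methyl-bearing stereocenter (the future C-18) with dr typically at least 95:5, raised further by chromatography.

Step 7
Reactants: 20 (4R)-4-benzyl-3-[(2S)-2-methylpent-4-enoyl]-1,3-oxazolidin-2-one
Product: 21 (2S)-2-methylpent-4-en-1-ol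
Conditions: LiBH4, Et2O, H2O (1 equiv), 0 °C
Reagents that add atoms: none
Why: Reductive cleavage of the N-acyl oxazolidinone at the exocyclic carbonyl gives the primary alcohol without touching the α-stereocenter or the alkene, and the auxiliary is recovered.

Step 8
Reactants: 21 (2S)-2-methylpent-4-en-1-ol; 16 3-[(3E,7Z)-8-iodo-4-methylnona-3,7-dien-1-yl]furan
Product: 23 (2S,6Z,10E)-13-(furan-3-yl)-2,6,10-trimethyltrideca-6,10-dien-1-ol, via alkylborane 22 (not isolated)
Conditions: 9-BBN-H (2.2 equiv), THF, 0 °C to rt; then 16, Pd(dppf)Cl2 (5 mol%), AsPh3, Cs2CO3, DMF/THF/H2O, rt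
Reagents that add atoms: none
Why: B-alkyl Suzuki–Miyaura coupling, in which one equivalent of borane is spent on the hydroxyl as a borinate, the second hydroborates the terminal alkene anti-Markovnikov, and oxidative addition of the vinyl iodide to zerovalent palladium, transmetalation and reductive elimination proceed with retention to give the Z-trisubstituted alkene while the remote stereocenter is untouched.

Step 9
Reactants: 23 (2S,6Z,10E)-13-(furan-3-yl)-2,6,10-trimethyltrideca-6,10-dien-1-ol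
Product: 24 (2S,6Z,10E)-13-(furan-3-yl)-2,6,10-trimethyltrideca-6,10-dienal
Conditions: DMP (Dess–Martin periodinane), NaHCO3, CH2Cl2, 0 °C to rt
Reagents that add atoms: none
Why: Dess–Martin oxidation under buffered non-basic conditions stops at the aldehyde without epimerising the α-stereocenter or attacking the furan and alkenes, and the aldehyde is used at once.

Step 10
Reactants: 25 3-methyltetronic acid (4-hydroxy-3-methylfuran-2(5H)-one)
Product: 26 4-methoxy-3-methylfuran-2(5H)-one
Conditions: Me2SO4, K2CO3, acetone, reflux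
Reagents that add atoms: dimethyl sulfate, COS(=O)(=O)OC
Why: O-Alkylation of the vinylogous acid with a hard methylating agent gives the methyl tetronate, which masks the acidic enol for the anion chemistry that follows.

Step 11
Reactants: 26 4-methoxy-3-methylfuran-2(5H)-one; 24 (2S,6Z,10E)-13-(furan-3-yl)-2,6,10-trimethyltrideca-6,10-dienal
Product: 28 5-[(2S,6Z,10E)-13-(furan-3-yl)-1-hydroxy-2,6,10-trimethyltrideca-6,10-dien-1-yl]-4-methoxy-3-methylfuran-2(5H)-one, via lithium furanolate 27 (not isolated)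
Conditions: LiN(i-Pr)2, THF, −78 °C; then 24, −78 °C; AcOH quench
Reagents that add atoms: none
Why: Aldol addition of the C-5-lithiated methyl tetronate (an aromatic 2-furanolate and a weak base) is fast at −78 °C so the α-chiral aldehyde is not enolised, and the two new stereocenters, formed as a mixture, are both removed in step 12.

Step 12
Reactants: 28 5-[(2S,6Z,10E)-13-(furan-3-yl)-1-hydroxy-2,6,10-trimethyltrideca-6,10-dien-1-yl]-4-methoxy-3-methylfuran-2(5H)-one
Product: 30 (5Z)-5-[(2S,6Z,10E)-13-(furan-3-yl)-2,6,10-trimethyltrideca-6,10-dien-1-ylidene]-4-methoxy-3-methylfuran-2(5H)-one, via mesylate 29 (not isolated)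
Conditions: MsCl, Et3N, CH2Cl2, 0 °C; then DBU, rt
Reagents that add atoms: none
Why: Mesylation followed by E1cB elimination through the acidic C-5 position gives the conjugated 5-ylidene butenolide as the thermodynamically preferred Z isomer (chain syn to the ring oxygen and away from the 4-methoxy group), while the C-18 stereocenter is retained.

Step 13
Reactants: 30 (5Z)-5-[(2S,6Z,10E)-13-(furan-3-yl)-2,6,10-trimethyltrideca-6,10-dien-1-ylidene]-4-methoxy-3-methylfuran-2(5H)-one
Product: 31 (5Z)-5-[(2S,6Z,10E)-13-(furan-3-yl)-2,6,10-trimethyltrideca-6,10-dien-1-ylidene]-4-hydroxy-3-methylfuran-2(5H)-one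
Conditions: n-PrSLi (from n-PrSH and n-BuLi), HMPA, rt; then 1 M HCl
Reagents that add atoms: none
Why: SN2 O-demethylation by the soft thiolate at the methyl group of the vinylogous ester releases the tetronate anion, which is protonated on acidic work-up, and no stereocenter or alkene geometry is touched.

**Compound list**

1 | 2-(furan-3-yl)ethanol | OCCc1ccoc1 | starting material
2 | 3-(2-bromoethyl)furan | BrCCc1ccoc1 | intermediate
3 | methacrolein (2-methylprop-2-enal) | CC(=C)C=O | starting material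
4 | [2-(furan-3-yl)ethyl]magnesium bromide | Br[Mg]CCc1ccoc1 | intermediate
5 | 5-(furan-3-yl)-2-methylpent-1-en-3-ol (racemic) | CC(=C)C(O)CCc1ccoc1 | intermediate
6 | triethyl orthoacetate (1,1,1-triethoxyethane) | CC(OCC)(OCC)OCC | starting material
7 | 3-[3-(1,1-diethoxyethoxy)-4-methylpent-4-en-1-yl]furan (mixed orthoester, racemic) | CCOC(C)(OCC)OC(CCc1ccoc1)C(C)=C | intermediate
8 | 3-{3-[(1-ethoxyethenyl)oxy]-4-methylpent-4-en-1-yl}furan (ketene acetal, racemic) | CCOC(=C)OC(CCc1ccoc1)C(C)=C | intermediate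
9 | ethyl (4E)-7-(furan-3-yl)-4-methylhept-4-enoate | CCOC(=O)CC/C(C)=C/CCc1ccoc1 | intermediate
10 | {[(4E)-1-ethoxy-7-(furan-3-yl)-4-methylhept-4-en-1-yl]oxy}bis(2-methylpropyl)alumane (aluminium hemiacetal) | CCOC(CC/C(C)=C/CCc1ccoc1)O[Al](CC(C)C)CC(C)C | intermediate
11 | (4E)-7-(furan-3-yl)-4-methylhept-4-enal | O=CCC/C(C)=C/CCc1ccoc1 | intermediate
12 | ethyltriphenylphosphonium iodide | CC[P+](c1ccccc1)(c1ccccc1)c1ccccc1.[I-] | starting material
13 | ethylidenetriphenylphosphorane | CC=P(c1ccccc1)(c1ccccc1)c1ccccc1 | intermediate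
14 | (1-iodoethyl)triphenylphosphonium iodide | CC([I])[P+](c1ccccc1)(c1ccccc1)c1ccccc1.[I-] | intermediate
15 | (1-iodoethylidene)triphenylphosphorane | CC([I])=P(c1ccccc1)(c1ccccc1)c1ccccc1 | intermediate
16 | 3-[(3E,7Z)-8-iodo-4-methylnona-3,7-dien-1-yl]furan | [I]/C(C)=C\CC/C(C)=C/CCc1ccoc1 | intermediate
17 | (4R)-4-benzyl-3-propanoyl-1,3-oxazolidin-2-one | CCC(=O)N1[C@H](Cc2ccccc2)COC1=O | starting material
18 | allyl iodide (3-iodoprop-1-ene) | C=CC[I] | starting material
19 | sodium (1Z)-1-[(4R)-4-benzyl-2-oxo-1,3-oxazolidin-3-yl]prop-1-en-1-olate | [Na+].C/C=C(\[O-])N1[C@H](Cc2ccccc2)COC1=O | intermediate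
20 | (4R)-4-benzyl-3-[(2S)-2-methylpent-4-enoyl]-1,3-oxazolidin-2-one | C=CC[C@H](C)C(=O)N1[C@H](Cc2ccccc2)COC1=O | intermediate
21 | (2S)-2-methylpent-4-en-1-ol | C=CC[C@H](C)CO | intermediate
22 | 9-{[(2S)-5-(9-borabicyclo[3.3.1]nonan-9-yl)-2-methylpentyl]oxy}-9-borabicyclo[3.3.1]nonane | B1(OC[C@@H](C)CCCB2C3CCCC2CCC3)C4CCCC1CCC4 | intermediate
23 | (2S,6Z,10E)-13-(furan-3-yl)-2,6,10-trimethyltrideca-6,10-dien-1-ol | OC[C@@H](C)CCC/C(C)=C\CC/C(C)=C/CCc1ccoc1 | intermediate
24 | (2S,6Z,10E)-13-(furan-3-yl)-2,6,10-trimethyltrideca-6,10-dienal | O=C[C@@H](C)CCC/C(C)=C\CC/C(C)=C/CCc1ccoc1 | intermediate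
25 | 3-methyltetronic acid (4-hydroxy-3-methylfuran-2(5H)-one) | CC1=C(O)COC1=O | starting material
26 | 4-methoxy-3-methylfuran-2(5H)-one | COC1=C(C)C(=O)OC1 | intermediate
27 | lithium 4-methoxy-3-methylfuran-2-olate | [Li+].COc1coc([O-])c1C | intermediate
28 | 5-[(2S,6Z,10E)-13-(furan-3-yl)-1-hydroxy-2,6,10-trimethyltrideca-6,10-dien-1-yl]-4-methoxy-3-methylfuran-2(5H)-one (mixture at C-5 and the carbinol carbon) | COC1=C(C)C(=O)OC1C(O)[C@@H](C)CCC/C(C)=C\CC/C(C)=C/CCc2ccoc2 | intermediate
29 | (2S,6Z,10E)-13-(furan-3-yl)-1-(3-methoxy-4-methyl-5-oxo-2,5-dihydrofuran-2-yl)-2,6,10-trimethyltrideca-6,10-dien-1-yl methanesulfonate (mixture at the same two carbons) | COC1=C(C)C(=O)OC1C(OS(C)(=O)=O)[C@@H](C)CCC/C(C)=C\CC/C(C)=C/CCc2ccoc2 | intermediate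
30 | (5Z)-5-[(2S,6Z,10E)-13-(furan-3-yl)-2,6,10-trimethyltrideca-6,10-dien-1-ylidene]-4-methoxy-3-methylfuran-2(5H)-one | CC1=C(OC)/C(=C/[C@@H](C)CCC/C(C)=C\CC/C(C)=C/CCc2ccoc2)OC1=O | intermediate
31 | (5Z)-5-[(2S,6Z,10E)-13-(furan-3-yl)-2,6,10-trimethyltrideca-6,10-dien-1-ylidene]-4-hydroxy-3-methylfuran-2(5H)-one | CC1=C(O)/C(=C/[C@@H](C)CCC/C(C)=C\CC/C(C)=C/CCc2ccoc2)OC1=O | target

**Totals**

Total step count: 13.
Longest linear sequence: 10 steps (steps 1, 2, 3, 4, 5, 8, 9, 11, 12, 13).

**Steps most likely to fail, with fallbacks**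

Step 5 (α-iodo Wittig): the yield is usually modest and the Z:E ratio is not perfect. The fallback sets out from 11 and comes back to the route at 23. Dibromoolefination of 11 (CBr4, PPh3, CH2Cl2, 0 °C) gives 3-[(3E)-8,8-dibromo-4-methylocta-3,7-dien-1-yl]furan F1. Trans-selective mono-methylation of the bromine anti to the chain (Me2Zn, Pd(DPEphos)Cl2 cat., THF) then gives 3-[(3E,7Z)-8-bromo-4-methylnona-3,7-dien-1-yl]furan F2 as essentially one isomer. F2 takes the place of 16 in the coupling with borane 22 of step 8, run with Pd(t-Bu3P)2 and Cs2CO3 so that the second substitution goes with retention, and delivers 23.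

Step 8 (B-alkyl Suzuki coupling on the free alcohol): the O-borinate may slow transmetalation or favour protodeiodination. The fallback gives up the protecting-group-free coupling; it sets out from 21 and comes back at 23. Silylation of 21 (TBSCl, imidazole, DMF) gives tert-butyl(dimethyl){[(2S)-2-methylpent-4-en-1-yl]oxy}silane F3. Hydroboration with 1.1 equiv of 9-BBN-H gives 9-[(4S)-5-{[tert-butyl(dimethyl)silyl]oxy}-4-methylpentyl]-9-borabicyclo[3.3.1]nonane F4. Coupling with 16 under the palladium conditions of step 8 gives tert-butyl{[(2S,6Z,10E)-13-(furan-3-yl)-2,6,10-trimethyltrideca-6,10-dien-1-yl]oxy}dimethylsilane F5, and Bu4NF in THF releases 23.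

Step 13 (thiolate demethylation): the thiolate may add to the dienyl lactone or scramble the C20 geometry. The fallback replaces the O-methyl group by a fluoride-labile group from the outset; it sets out from 25 (and uses 24) and comes back at 31.
- Mitsunobu etherification of 25 with 2-(trimethylsilyl)ethanol (PPh3, DIAD, THF) gives 3-methyl-4-[2-(trimethylsilyl)ethoxy]furan-2(5H)-one F6.
- LiN(i-Pr)2 at −78 °C gives lithium 3-methyl-4-[2-(trimethylsilyl)ethoxy]furan-2-olate F7.
- Addition to 24 gives 5-[(2S,6Z,10E)-13-(furan-3-yl)-1-hydroxy-2,6,10-trimethyltrideca-6,10-dien-1-yl]-3-methyl-4-[2-(trimethylsilyl)ethoxy]furan-2(5H)-one F8.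
- MsCl and Et3N give (2S,6Z,10E)-13-(furan-3-yl)-2,6,10-trimethyl-1-{4-methyl-5-oxo-3-[2-(trimethylsilyl)ethoxy]-2,5-dihydrofuran-2-yl}trideca-6,10-dien-1-yl methanesulfonate F9.
- DBU gives (5Z)-5-[(2S,6Z,10E)-13-(furan-3-yl)-2,6,10-trimethyltrideca-6,10-dien-1-ylidene]-3-methyl-4-[2-(trimethylsilyl)ethoxy]furan-2(5H)-one F10.
- Bu4NF in THF followed by dilute HCl gives 31.

**Further compounds**

F1 | step 5 | 3-[(3E)-8,8-dibromo-4-methylocta-3,7-dien-1-yl]furan | BrC(Br)=CCC/C(C)=C/CCc1ccoc1
F2 | step 5 | 3-[(3E,7Z)-8-bromo-4-methylnona-3,7-dien-1-yl]furan | Br/C(C)=C\CC/C(C)=C/CCc1ccoc1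
F3 | step 8 | tert-butyl(dimethyl){[(2S)-2-methylpent-4-en-1-yl]oxy}silane | C=CC[C@H](C)CO[Si](C)(C)C(C)(C)C
F4 | step 8 | 9-[(4S)-5-{[tert-butyl(dimethyl)silyl]oxy}-4-methylpentyl]-9-borabicyclo[3.3.1]nonane | CC(C)(C)[Si](C)(C)OC[C@@H](C)CCCB1C2CCCC1CCC2
F5 | step 8 | tert-butyl{[(2S,6Z,10E)-13-(furan-3-yl)-2,6,10-trimethyltrideca-6,10-dien-1-yl]oxy}dimethylsilane | CC(C)(C)[Si](C)(C)OC[C@@H](C)CCC/C(C)=C\CC/C(C)=C/CCc1ccoc1
F6 | step 13 | 3-methyl-4-[2-(trimethylsilyl)ethoxy]furan-2(5H)-one | C[Si](C)(C)CCOC1=C(C)C(=O)OC1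
F7 | step 13 | lithium 3-methyl-4-[2-(trimethylsilyl)ethoxy]furan-2-olate | [Li+].C[Si](C)(C)CCOc1coc([O-])c1C
F8 | step 13 | 5-[(2S,6Z,10E)-13-(furan-3-yl)-1-hydroxy-2,6,10-trimethyltrideca-6,10-dien-1-yl]-3-methyl-4-[2-(trimethylsilyl)ethoxy]furan-2(5H)-one | C[Si](C)(C)CCOC1=C(C)C(=O)OC1C(O)[C@@H](C)CCC/C(C)=C\CC/C(C)=C/CCc2ccoc2
F9 | step 13 | (2S,6Z,10E)-13-(furan-3-yl)-2,6,10-trimethyl-1-{4-methyl-5-oxo-3-[2-(trimethylsilyl)ethoxy]-2,5-dihydrofuran-2-yl}trideca-6,10-dien-1-yl methanesulfonate | C[Si](C)(C)CCOC1=C(C)C(=O)OC1C(OS(C)(=O)=O)[C@@H](C)CCC/C(C)=C\CC/C(C)=C/CCc2ccoc2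
F10 | step 13 | (5Z)-5-[(2S,6Z,10E)-13-(furan-3-yl)-2,6,10-trimethyltrideca-6,10-dien-1-ylidene]-3-methyl-4-[2-(trimethylsilyl)ethoxy]furan-2(5H)-one | CC1=C(OCC[Si](C)(C)C)/C(=C/[C@@H](C)CCC/C(C)=C\CC/C(C)=C/CCc2ccoc2)OC1=O
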